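Reading an order off two charges is a trap: the reagent charged is not the reagent in the flask at the mark, 30 % conversion of both substrates together, for by then the products have drawn a fixed debt from it.

| flask | left-handed substrate | right-handed substrate | reagent | free catalyst | remark |
|---|---|---|---|---|---|
| delta | 0.79 M | 0.79 M | 2 equiv | 0.1 mol% | the very flask that is asked about, followed so far |
| epsilon | 0.79 M | 0.79 M | 1.3 equiv | 0.1 mol% | run made earlier |
| flask | 0.79 M | 0.79 M | 2.00 equiv | 0.1 mol% |  |

delta run (percent of the left-handed substrate and right-handed substrate together charged)

| time / min | left-handed product / % | left-handed substrate / % |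
|---|---|---|
| 8.00 | 6.1 | 44.1 |
| 12.0 | 9.2 | 42.4 |
| 20.0 | 12.1 | 37.4 |
| 30.0 | 15.3 | 34.6 |
| 50.0 | 20.1 | 29.6 |
| 80.0 | 24.7 | 26.4 |
| 120 | 28.4 | 22.1 |

epsilon run (percent of the left-handed substrate and right-handed substrate together charged)

| time / h | left-handed product / % | left-handed substrate / % |
|---|---|---|
| 0.333 | 8.7 | 42.1 |
| 0.500 | 10.6 | 39.3 |
| 0.833 | 15.0 | 35.3 |
| 1.33 | 17.2 | 32.5 |
| 2.00 | 20.0 | 30.0 |
| 3.00 | 22.1 | 28.1 |
| 4.00 | 22.6 | 27.1 |

(scatter of a reading: 0.5 percentage points)

- apparent order in reagent when 30 % of the left-handed substrate and right-handed substrate together are converted (percent change of the rate of making left-handed product for one percent more reagent charged)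
- factor on the rate of making left-handed product when 30 % of the left-handed substrate and right-handed substrate together are converted if free catalyst is charged twice over

- free catalyst is single-handed; left-handed substrate and right-handed substrate are mirror images of each other, charged as a racemate, each of them at the stated concentration
- the numbers in the tables scatter by 0.5 percentage points (one standard deviation)
- steps thought possible: free catalyst + left-handed substrate <-> catalyst intermediate A; free catalyst + right-handed substrate <-> catalyst intermediate B; reagent + catalyst intermediate A -> free catalyst + left-handed product; reagent + catalyst intermediate B -> free catalyst + right-handed product; 2 reagent -> self-condensation product; reagent + free catalyst -> spent catalyst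
- no earlier run changes the charge of free catalyst; that part of a forecast is a guess

We climb the time scales from short to long. At 8.00 min in the delta run, left-handed product and left-handed substrate already sum to 50.2 %, so the catalyst intermediates hold little of the left-handed substrate and we freeze them. Next comes conversion: the delta run shows 15.3 % left-handed product at 30.0 min, which we take to lie near the mark if the unseen right-handed side keeps roughly pace. Later comes the end of reagent: the epsilon run reads 22.6 % at 4.00 h and is flattening, with reagent the likely limiting reagent.

At a fixed conversion the two substrates together stand the same whatever the reagent charge, so we take reagent as what varies. Each turnover takes one reagent, so we let the rate follow the reagent left, to the first power. That makes the order our leverage: the percent change in reagent left at the mark for one percent more charged.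

charged 1.58 M, debt 0.474 M

leverage = charged / (charged − debt) = 1.43

This counts the products' debt, not the side steps. No run varied the catalyst, so for that factor we guess a little above 2.

The forecast gave an order of 2 (1.3 to 3), from a rate ratio that “gives an order near 1.9”, and a factor of 2.9 (2.1 to 3.7).

The flask gives an order of 1.5 and a factor of 2.52.

    free catalyst + left-handed substrate ⇌ catalyst intermediate A (K = 0.300 M⁻¹, k = 760 M⁻¹ min⁻¹)
    free catalyst + right-handed substrate ⇌ catalyst intermediate B (K = 3.40 M⁻¹, k = 390 M⁻¹ min⁻¹)
    reagent + catalyst intermediate A → free catalyst + left-handed product (k = 170 M⁻¹ min⁻¹)
    reagent + catalyst intermediate B → free catalyst + right-handed product (k = 19.0 M⁻¹ min⁻¹)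
    2 reagent → self-condensation product (k = 0.00500 M⁻¹ min⁻¹)
    reagent + free catalyst → spent catalyst (k = 0.0100 M⁻¹ min⁻¹)

At the mark the epsilon run carries the same product debt on a smaller charge, so its leverage is 1.86, against 1.43 for the delta run, and on that debt alone the delta run keeps 2.00 times the reagent of the epsilon run. The slopes of left-handed product, 20.0 min to 50.0 min in delta and 0.500 h to 1.33 h in epsilon, read a ratio of 2.01. In the flask, the order leans in part on the way back from catalyst intermediate A: a simulated run without that way back has an order of 0.65, not 1.5.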